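The trans C4–Br/C5–Cl pair on the cyclohexane ring (C1 = carbinol carbon, C4 = C(Br)CH3, C5 = CHCl, side chain from C7) is read as the footprint of a C4=C5 alkene. Opening the ring at that bond leaves an open-chain diene with a single stereocentre, the fully substituted C1. Ring-closing metathesis of ethyl (S)-2-allyl-2-hydroxy-5-methylhex-5-enoate therefore forms the six-membered carbocycle and its trisubstituted double bond in one operation. The C1 hydroxyl then steers epoxidation. The C7 ester keeps C1 from ionising while both halogens are installed. The (R)-configured C8–C11 fragment is added last.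

Key step: step 3

Numbering: ring C1 (carbinol), C2, C3, C4 (Br, CH3), C5 (Cl), C6; chain C7 (on C1), C8, C9, C10 (carbinol), C11 (isopropenyl carbon). In the target the C1–OH and C4–Br lie on one ring face and C5–Cl on the other. The descriptors are 1S, 4R, 5R, 10R.
Assumption: the sense of induction of the allylboration catalyst in step 2 is taken from its behaviour with other α-keto esters. Both antipodes derive from valine, so the one that attacks the Si face of the ketone is used.

Step 1
Reactants: 1 4-bromo-2-methylbut-1-ene; 2 diethyl oxalate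
Product: 4 ethyl 5-methyl-2-oxohex-5-enoate, via 3-methylbut-3-enylmagnesium bromide 3 (not isolated)
Conditions: Mg, THF, rt; then added slowly to 2 (2 equiv), THF/Et2O, −78 °C; aq NH4Cl
Reagents that add atoms: magnesium, [Mg] (stays only in 3)
Why: Acylation of a Grignard reagent by diethyl oxalate stops at the α-keto ester because the magnesium hemiketal formed at −78 °C survives until the quench and inverse addition keeps the oxalate in excess.

Step 2
Reactants: 4 ethyl 5-methyl-2-oxohex-5-enoate; 5 allylboronic acid pinacol ester
Product: 6 ethyl (S)-2-allyl-2-hydroxy-5-methylhex-5-enoate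
Conditions: 5 (1.3 equiv), chiral aminophenol 2-{[3-(tert-butyl)-2-hydroxybenzyl]amino}-N,N,3-trimethylbutanamide (5 mol %), NaOt-Bu (10 mol %), MeOH (2 equiv), toluene, 22 °C
Reagents that add atoms: none
Why: In this catalytic enantioselective allylboration of an α-keto ester the aminophenol exchanges with the boronate to give a chiral allylboron species that binds the activated ketone in a closed six-membered transition state and delivers allyl to its Si face, which sets C1 as S, while methanol releases the product and turns the catalyst over.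

Step 3
Reactants: 6 ethyl (S)-2-allyl-2-hydroxy-5-methylhex-5-enoate
Product: 7 ethyl (S)-1-hydroxy-4-methylcyclohex-3-ene-1-carboxylate
Conditions: second-generation Grubbs catalyst (H2IMes)(PCy3)Cl2Ru=CHPh (3 mol %), 1,4-benzoquinone (10 mol %), CH2Cl2 (0.01 M), 40 °C, argon sparge
Reagents that add atoms: none
Why: The ruthenium benzylidene first exchanges with the unhindered allyl terminus, the new alkylidene adds across the tethered 1,1-disubstituted alkene in a [2+2] step, and cycloreversion of the ruthenacyclobutane gives the C4=C5 bond together with a Ru=CH2 carrier that leaves as ethylene in the next turnover. The closest known reaction type is ring-closing metathesis of 1,7-dienes to trisubstituted cyclohexenes that carry a free tertiary alcohol. The one ring formed, the carbocycle C1–C6, closes by intramolecular alkylidene–alkene exchange between C5 of the allyl arm and C4 of the methylbutenyl arm. No stereocentre is created, and the quaternary C1 is remote from the metal and passes through unchanged. The step needs cyclisation to win over dimerisation and over migration of the allyl double bond, which is secured by geminal substitution at C1 (it presses the two arms together), high dilution, irreversible escape of ethylene, benzoquinone as a trap for ruthenium hydrides, and the absence of any third alkene.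

Step 4
Reactants: 7 ethyl (S)-1-hydroxy-4-methylcyclohex-3-ene-1-carboxylate
Product: 8 ethyl (1S,3S,6R)-3-hydroxy-6-methyl-7-oxabicyclo[4.1.0]heptane-3-carboxylate (epoxide oxygen cis to the C1 hydroxyl)
Conditions: VO(acac)2 (3 mol %), t-BuOOH (1.5 equiv, decane), CH2Cl2, 0 °C to rt
Reagents that add atoms: tert-butyl hydroperoxide, CC(C)(C)OO
Why: In this hydroxyl-directed vanadium-catalysed epoxidation of a homoallylic cyclohexenol the pseudoaxial C1 alkoxide binds the vanadium alkyl peroxide and hands oxygen to the alkene face it occupies, so C4 and C5 are both oxygenated cis to the C1 hydroxyl, as with closely related 1-alkyl-4-methylcyclohex-3-en-1-ols.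

Step 5
Reactants: 8 syn-epoxy alcohol
Product: 9 ethyl (1S,3S,6R)-6-methyl-3-(triethylsilyloxy)-7-oxabicyclo[4.1.0]heptane-3-carboxylate
Conditions: Et3SiOTf (1.2 equiv), 2,6-lutidine (2 equiv), CH2Cl2, −78 °C
Reagents that add atoms: triethylsilyl trifluoromethanesulfonate, CC[Si](CC)(CC)OS(=O)(=O)C(F)(F)F
Why: Silylation of a tertiary alcohol with a silyl triflate and a hindered pyridine is fast at −78 °C, where the epoxide is untouched, and it masks the C1 oxygen, which could otherwise bridge to C4 (7-oxabicyclo[2.2.1]heptane formation) in the two acidic steps that follow.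

Step 6
Reactants: 9 silylated epoxide
Product: 10 ethyl (1S,3R,4R)-3-chloro-4-hydroxy-4-methyl-1-(triethylsilyloxy)cyclohexane-1-carboxylate
Conditions: LiCl (5 equiv), AcOH (3 equiv), THF, rt to 40 °C
Reagents that add atoms: lithium chloride, [Li+].[Cl-]
Why: Epoxide opening by lithium chloride under weak-acid assistance is an SN2 process at the secondary C5 from the face opposite the oxygen, which inverts C5 (Cl trans to the C1 oxygen) and leaves C4 as the tertiary alcohol, and the trans-diaxial (Fürst–Plattner) path is open because the two C1 substituents are similar in size and both half-chairs are populated.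

Step 7
Reactants: 10 chlorohydrin
Product: 11 ethyl (1S,3R,4R)-4-bromo-3-chloro-4-methyl-1-(triethylsilyloxy)cyclohexane-1-carboxylate
Conditions: Me3SiBr (3 equiv), CH2Cl2, −20 °C to rt, short contact time
Reagents that add atoms: bromotrimethylsilane, C[Si](C)(C)Br
Why: The exchange of a tertiary alcohol for bromide with Me3SiBr runs by SN1 ionisation at C4 only, since C1 is alpha to the ester, and neighbouring-group participation of the antiperiplanar C5 chlorine (a chlorine-bridged cation, as in the classical halohydrin-to-dihalide conversions that go with retention) shields the lower face, so bromide enters on the face the oxygen left and trans to chlorine, which keeps C4 as R.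

Step 8
Reactants: 11 bromochloro ester
Product: 12 (1S,3R,4R)-4-bromo-3-chloro-4-methyl-1-(triethylsilyloxy)cyclohexane-1-carbaldehyde
Conditions: i-Bu2AlH (1.2 equiv), CH2Cl2, −78 °C; aq potassium sodium tartrate
Reagents that add atoms: none
Why: In this partial ester reduction the aluminium hemiacetal next to the quaternary, oxygenated C1 is stable at −78 °C and collapses to the aldehyde only on work-up, and alkyl halides are inert to the hydride at this temperature.

Step 9
Reactants: 13 (R)-2-hydroxy-1,2,2-triphenylethyl acetate; 14 methacrolein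
Product: 16 (R)-2-hydroxy-1,2,2-triphenylethyl (R)-3-hydroxy-4-methylpent-4-enoate, via dilithio enolate 15 (not isolated)
Conditions: LiN(i-Pr)2 (2.1 equiv), THF, −78 to 0 °C; 14, THF/2-methylbutane, −125 °C; aq NH4Cl; recrystallise
Reagents that add atoms: lithium diisopropylamide, [Li]N(C(C)C)C(C)C (lithium stays only in 15)
Why: In this auxiliary-controlled acetate aldol addition the doubly deprotonated (R)-triphenylglycol acetate attacks methacrolein in the same facial sense as it does 2-methylpropanal, which sets C10 as R, and the crystalline adduct can be freed of its minor diastereomer.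

Step 10
Reactants: 16 aldol adduct
Product: 17 (R)-2-hydroxy-1,2,2-triphenylethyl (R)-3-(tert-butyldimethylsilyloxy)-4-methylpent-4-enoate
Conditions: TBSCl (1.3 equiv), imidazole (2.5 equiv), DMF, rt
Reagents that add atoms: tert-butyldimethylsilyl chloride, CC(C)(C)[Si](C)(C)Cl
Why: Silyl ether formation with TBSCl and imidazole takes only the secondary allylic alcohol because the tertiary diphenylcarbinol of the auxiliary is too hindered.

Step 11
Reactants: 17 silylated aldol adduct
Product: 18 (R)-3-(tert-butyldimethylsilyloxy)-4-methylpent-4-en-1-ol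
Conditions: i-Bu2AlH (3.5 equiv), CH2Cl2, −78 to 0 °C; aq potassium sodium tartrate
Reagents that add atoms: none
Why: Reductive cleavage of the ester with excess i-Bu2AlH gives the primary alcohol and frees the auxiliary diol without touching C10 or the alkene.

Step 12
Reactants: 18 primary alcohol
Product: 19 (R)-5-bromo-3-(tert-butyldimethylsilyloxy)-2-methylpent-1-ene
Conditions: CBr4 (1.3 equiv), PPh3 (1.4 equiv), CH2Cl2, 0 °C
Reagents that add atoms: carbon tetrabromide, BrC(Br)(Br)Br
Why: The Appel bromination displaces the primary alkoxyphosphonium ion by SN2 attack two carbons away from C10, whose configuration is therefore not at risk.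

Step 13
Reactants: 19 side-chain bromide; 12 ring aldehyde
Product: 21 (4R)-1-[(1S,3R,4R)-4-bromo-3-chloro-4-methyl-1-(triethylsilyloxy)cyclohexyl]-4-(tert-butyldimethylsilyloxy)-5-methylhex-5-en-1-ol (both C7 epimers), via side-chain Grignard reagent 20 (not isolated)
Conditions: Mg, THF, rt (decanted from excess metal); 12, THF, −78 °C; AcOH/THF quench at −78 °C
Reagents that add atoms: magnesium, [Mg] (stays only in 20)
Why: Grignard addition to a non-enolisable aldehyde is far faster at −78 °C than any reaction of the reagent with the tertiary bromide or the secondary chloride, the C7 epimer mixture is harmless because C7 becomes sp2 in the next step, and the cold quench prevents silyl migration from the C1 to the C7 oxygen.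

Step 14
Reactants: 21 C7 carbinols
Product: 22 (4R)-1-[(1S,3R,4R)-4-bromo-3-chloro-4-methyl-1-(triethylsilyloxy)cyclohexyl]-4-(tert-butyldimethylsilyloxy)-5-methylhex-5-en-1-one
Conditions: Dess–Martin periodinane (1.5 equiv), NaHCO3, CH2Cl2, 0 °C to rt
Reagents that add atoms: none
Why: The buffered Dess–Martin oxidation is neutral and turns both C7 epimers into one ketone without affecting halides, silyl ethers or the alkene.

Step 15
Reactants: 22 ketone
Product: 23 (5R)-2-[(1S,3R,4R)-4-bromo-3-chloro-4-methyl-1-(triethylsilyloxy)cyclohexyl]-5-(tert-butyldimethylsilyloxy)-6-methyl-1-(trimethylsilyl)hept-6-en-2-ol (C7 configuration not controlled)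
Conditions: Me3SiCH2Li (3 equiv), anhydrous CeCl3 (3 equiv), THF, −78 °C; then 22, −78 to −40 °C
Reagents that add atoms: (trimethylsilyl)methyllithium, [Li]C[Si](C)(C)C
Why: In this first half of a Peterson olefination the weakly basic, strongly oxophilic organocerium reagent adds to the hindered, enolisable ketone at low temperature without dehydrohalogenation, and the configuration of the new C7 carbinol is irrelevant because it is erased in the next step.

Step 16
Reactants: 23 β-hydroxysilane
Product: 24 (1S,3R,4R)-4-bromo-3-chloro-1-[(5R)-5-hydroxy-6-methylhepta-1,6-dien-2-yl]-4-methylcyclohexan-1-ol (target)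
Conditions: HF·pyridine, THF, 0 °C to rt
Reagents that add atoms: none
Why: Acid-induced Peterson elimination of the tertiary β-hydroxysilane places the double bond only between C7 and the former CH2Si carbon, and the same reagent cleaves the TES and TBS ethers under conditions too weakly basic for loss of HBr and too weakly acidic for ionisation of the allylic alcohols.

Compound list
1 | 4-bromo-2-methylbut-1-ene | C=C(C)CCBr | starting material
2 | diethyl oxalate | CCOC(=O)C(=O)OCC | starting material
3 | 3-methylbut-3-enylmagnesium bromide | C=C(C)CC[Mg]Br | intermediate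
4 | ethyl 5-methyl-2-oxohex-5-enoate | CCOC(=O)C(=O)CCC(C)=C | intermediate
5 | allylboronic acid pinacol ester | C=CCB1OC(C)(C)C(C)(C)O1 | starting material
6 | ethyl (S)-2-allyl-2-hydroxy-5-methylhex-5-enoate | CCOC(=O)[C@@](O)(CC=C)CCC(C)=C | intermediate
7 | ethyl (S)-1-hydroxy-4-methylcyclohex-3-ene-1-carboxylate | CCOC(=O)[C@]1(O)CCC(C)=CC1 | intermediate
8 | ethyl (1S,3S,6R)-3-hydroxy-6-methyl-7-oxabicyclo[4.1.0]heptane-3-carboxylate | CCOC(=O)[C@]1(O)CC[C@@]2(C)O[C@H]2C1 | intermediate
9 | ethyl (1S,3S,6R)-6-methyl-3-(triethylsilyloxy)-7-oxabicyclo[4.1.0]heptane-3-carboxylate | CCOC(=O)[C@]1(O[Si](CC)(CC)CC)CC[C@@]2(C)O[C@H]2C1 | intermediate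
10 | ethyl (1S,3R,4R)-3-chloro-4-hydroxy-4-methyl-1-(triethylsilyloxy)cyclohexane-1-carboxylate | CCOC(=O)[C@]1(O[Si](CC)(CC)CC)CC[C@@](C)(O)[C@H](Cl)C1 | intermediate
11 | ethyl (1S,3R,4R)-4-bromo-3-chloro-4-methyl-1-(triethylsilyloxy)cyclohexane-1-carboxylate | CCOC(=O)[C@]1(O[Si](CC)(CC)CC)CC[C@@](C)(Br)[C@H](Cl)C1 | intermediate
12 | (1S,3R,4R)-4-bromo-3-chloro-4-methyl-1-(triethylsilyloxy)cyclohexane-1-carbaldehyde | O=C[C@]1(O[Si](CC)(CC)CC)CC[C@@](C)(Br)[C@H](Cl)C1 | intermediate
13 | (R)-2-hydroxy-1,2,2-triphenylethyl acetate | CC(=O)O[C@H](c1ccccc1)C(O)(c1ccccc1)c1ccccc1 | starting material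
14 | methacrolein | C=C(C)C=O | starting material
15 | dilithio enolate of 13 | C=C(O[Li])O[C@H](c1ccccc1)C(O[Li])(c1ccccc1)c1ccccc1 | intermediate
16 | (R)-2-hydroxy-1,2,2-triphenylethyl (R)-3-hydroxy-4-methylpent-4-enoate | C=C(C)[C@H](O)CC(=O)O[C@H](c1ccccc1)C(O)(c1ccccc1)c1ccccc1 | intermediate
17 | (R)-2-hydroxy-1,2,2-triphenylethyl (R)-3-(tert-butyldimethylsilyloxy)-4-methylpent-4-enoate | C=C(C)[C@H](O[Si](C)(C)C(C)(C)C)CC(=O)O[C@H](c1ccccc1)C(O)(c1ccccc1)c1ccccc1 | intermediate
18 | (R)-3-(tert-butyldimethylsilyloxy)-4-methylpent-4-en-1-ol | C=C(C)[C@H](O[Si](C)(C)C(C)(C)C)CCO | intermediate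
19 | (R)-5-bromo-3-(tert-butyldimethylsilyloxy)-2-methylpent-1-ene | C=C(C)[C@H](O[Si](C)(C)C(C)(C)C)CCBr | intermediate
20 | (R)-[3-(tert-butyldimethylsilyloxy)-4-methylpent-4-enyl]magnesium bromide | C=C(C)[C@H](O[Si](C)(C)C(C)(C)C)CC[Mg]Br | intermediate
21 | (4R)-1-[(1S,3R,4R)-4-bromo-3-chloro-4-methyl-1-(triethylsilyloxy)cyclohexyl]-4-(tert-butyldimethylsilyloxy)-5-methylhex-5-en-1-ol, C7 epimers | C=C(C)[C@H](O[Si](C)(C)C(C)(C)C)CCC(O)[C@]1(O[Si](CC)(CC)CC)CC[C@@](C)(Br)[C@H](Cl)C1 | intermediate
22 | (4R)-1-[(1S,3R,4R)-4-bromo-3-chloro-4-methyl-1-(triethylsilyloxy)cyclohexyl]-4-(tert-butyldimethylsilyloxy)-5-methylhex-5-en-1-one | C=C(C)[C@H](O[Si](C)(C)C(C)(C)C)CCC(=O)[C@]1(O[Si](CC)(CC)CC)CC[C@@](C)(Br)[C@H](Cl)C1 | intermediate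
23 | (5R)-2-[(1S,3R,4R)-4-bromo-3-chloro-4-methyl-1-(triethylsilyloxy)cyclohexyl]-5-(tert-butyldimethylsilyloxy)-6-methyl-1-(trimethylsilyl)hept-6-en-2-ol, C7 not defined | C=C(C)[C@H](O[Si](C)(C)C(C)(C)C)CCC(O)(C[Si](C)(C)C)[C@]1(O[Si](CC)(CC)CC)CC[C@@](C)(Br)[C@H](Cl)C1 | intermediate
24 | (1S,3R,4R)-4-bromo-3-chloro-1-[(5R)-5-hydroxy-6-methylhepta-1,6-dien-2-yl]-4-methylcyclohexan-1-ol | C=C(C)[C@H](O)CCC(=C)[C@]1(O)CC[C@@](C)(Br)[C@H](Cl)C1 | target

Total step count: 16. Longest linear sequence: 12 steps (steps 1–8 and 13–16).

Steps most likely to fail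

1. Step 7.
   - What may go wrong: The C4 cation may be captured from the wrong face. Proton loss to allylic chlorides followed by unselective re-addition of HBr would also erode the C4 configuration. Ionisation slowed by the electron-withdrawing chlorine could force conditions under which the silyl ether at C1 is lost.
   - Fallback: The cation is replaced by a radical, and the fallback sets out from 10. Acylation of the C4 hydroxyl with methyl chlorooxoacetate (Et3N, DMAP, CH2Cl2) should give the C4 methyl oxalate F1. One equivalent of aqueous CsOH in THF should then give the cesium oxalate F2. Blue-light irradiation of the latter with Ir[dF(CF3)ppy]2(dtbbpy)PF6 and diethyl 2-bromo-2-methylmalonate should release carbon dioxide twice and leave a tertiary C4 radical. That radical abstracts bromine anti to the pseudoaxial C5–Cl bond, as β-halocyclohexyl radicals tend to do. The sequence returns to the route at 11.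

2. Step 6.
   - What may go wrong: Acid-assisted stretching of the tertiary C4–O bond may divert chloride to C4. The ester that must sit axial in the trans-diaxial transition state may slow attack at C5.
   - Fallback: The fallback sets out from 9 and makes use of the tertiary opening. HCl in Et2O/CH2Cl2 at −78 °C should give, by trans-diaxial opening at C4, the C4-chloro C5-alcohol F3 (chlorine on the lower face, hydroxyl on the upper face). Tf2O and 2,6-lutidine at −78 °C should give the C5 triflate F4. On warming with Bu4NBr this triflate should ionise with assistance from the antiperiplanar chlorine. After the shift of chlorine from C4 to C5 the same chlorine-bridged cation as in step 7 results, and bromide opens it at the tertiary C4 from the upper face. The sequence returns at 11 and bypasses 10.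

3. Step 15.
   - What may go wrong: Slow addition to the crowded carbonyl group may let enolisation or base-induced loss of HBr compete.
   - Fallback: The fallback sets out from 22 and uses a non-basic titanium alkylidene in place of a carbanion. Cp2TiMe2 in toluene at 65 °C generates Cp2Ti=CH2, which methylenates the ketone through an oxatitanacyclobutane to give the bis-silyl ether of the target F5. HF·pyridine in THF then removes both silyl groups, and the sequence returns at 24.

Further compounds
F1 | step 7 | ethyl (1S,3R,4R)-3-chloro-4-[(2-methoxy-2-oxoacetyl)oxy]-4-methyl-1-(triethylsilyloxy)cyclohexane-1-carboxylate | CCOC(=O)[C@]1(O[Si](CC)(CC)CC)CC[C@@](C)(OC(=O)C(=O)OC)[C@H](Cl)C1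
F2 | step 7 | cesium 2-{[(1R,2R,4S)-2-chloro-4-(ethoxycarbonyl)-1-methyl-4-(triethylsilyloxy)cyclohexyl]oxy}-2-oxoacetate | CCOC(=O)[C@]1(O[Si](CC)(CC)CC)CC[C@@](C)(OC(=O)C(=O)[O-])[C@H](Cl)C1.[Cs+]
F3 | step 6 | ethyl (1S,3S,4S)-4-chloro-3-hydroxy-4-methyl-1-(triethylsilyloxy)cyclohexane-1-carboxylate | CCOC(=O)[C@]1(O[Si](CC)(CC)CC)CC[C@](C)(Cl)[C@@H](O)C1
F4 | step 6 | ethyl (1S,3S,4S)-4-chloro-4-methyl-1-(triethylsilyloxy)-3-(trifluoromethylsulfonyloxy)cyclohexane-1-carboxylate | CCOC(=O)[C@]1(O[Si](CC)(CC)CC)CC[C@](C)(Cl)[C@@H](OS(=O)(=O)C(F)(F)F)C1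
F5 | step 15 | (1S,3R,4R)-4-bromo-3-chloro-1-[(5R)-5-(tert-butyldimethylsilyloxy)-6-methylhepta-1,6-dien-2-yl]-4-methyl-1-(triethylsilyloxy)cyclohexane | C=C(C)[C@H](O[Si](C)(C)C(C)(C)C)CCC(=C)[C@]1(O[Si](CC)(CC)CC)CC[C@@](C)(Br)[C@H](Cl)C1
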